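**Retrosynthetic overview**

1. Locants: oxolane O1, C2, C3, C4, C5; Ca is the (S)-carbinol carbon on C3, Cb the (R)-carbinol carbon on C4.
2. Target ⇒ (hydrogenolysis, desilylation, Felkin–Anh reduction at Ca) trans-3-aroyloxolane 13, which already holds the only ring.
3. 13 ⇒ acyclic aryl ketone 10 by the C2–C3 disconnection. The enabling feature is that the Ca carbonyl can enolise only towards C3 and stands 1,4 to O1, whose methoxymethyl acetal carbon is C2 itself; the enol carbon C3 and the oxocarbenium carbon C2 are therefore the two ends of the chain C3–C4–C5–O1–C2 and close the oxolane. A protecting-group carbon becomes a ring atom.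
4. 10 ⇒ γ-keto aldehyde 6 + aryl Grignard 8 (Cb–aryl bond; the same acetal chelates magnesium and sets Cb); 6 ⇒ 3-(methoxymethoxy)propanal 4 + bromo ketone 5 (C3–C4 bond by organo-photoredox α-alkylation, the only external asymmetric induction, sets C4).
5. Ring order: a single ring, closed in step 6; the stereocentres are relayed C4 → Cb → C3 → Ca.

Key step: step 6

Remark: 5 and 7 are taken as purchasable; aldehyde 4 is made in two steps from but-3-en-1-ol because its commercial supply is uncertain.

**Route**

Step 1
Reactants: 1 but-3-en-1-ol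
Product: 2 4-(methoxymethoxy)but-1-ene
Conditions: MOMCl, iPr2NEt, CH2Cl2, 0 °C → rt
Reagents that add atoms: chloromethyl methyl ether, COCCl
Why: O-alkylation of the primary alcohol by the α-chloro ether (MOM acetal formation) should be clean, and the acetal CH2 installed here is the carbon that later becomes C2 of the oxolane.

Step 2
Reactants: 2 4-(methoxymethoxy)but-1-ene
Product: 4 3-(methoxymethoxy)propanal, via secondary ozonide 3 (not isolated)
Conditions: O3, CH2Cl2, −78 °C; then Me2S, −78 °C → rt
Reagents that add atoms: ozone, [O-][O+]=O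
Why: Ozonolysis of the terminal alkene with reductive work-up should give the aldehyde without touching the acetal.

Step 3
Reactants: 4 3-(methoxymethoxy)propanal (in excess); 5 2-bromo-1-[4-(benzyloxy)-3-methoxyphenyl]ethan-1-one
Product: 6 (2R)-4-[4-(benzyloxy)-3-methoxyphenyl]-2-[(methoxymethoxy)methyl]-4-oxobutanal
Conditions: (2S,5R)-2-tert-butyl-3,5-dimethylimidazolidin-4-one·TfOH (20 mol %), Ru(bpy)3Cl2 (0.5 mol %), 2,6-lutidine, DMF, blue LEDs, rt
Reagents that add atoms: none
Why: Enantioselective organo-photoredox α-alkylation of an aldehyde, in which the phenacyl radical from reductive C–Br cleavage adds to the face of the E-enamine not shielded by the 5-methyl group of the catalyst, should set C4 as R (the (2R,5S) antipode of the catalyst is expected to give the S series).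

Step 4
Reactants: 6 (2R)-4-[4-(benzyloxy)-3-methoxyphenyl]-2-[(methoxymethoxy)methyl]-4-oxobutanal; 7 1-(benzyloxy)-4-bromo-2-methoxybenzene
Product: 9 (3R,4R)-1,4-bis[4-(benzyloxy)-3-methoxyphenyl]-4-hydroxy-3-[(methoxymethoxy)methyl]butan-1-one, via arylmagnesium bromide 8 (not isolated)
Conditions: 7, Mg, Et2O, reflux → 8; 6, MgBr2·OEt2, CH2Cl2, −78 °C, then 8; then H2O
Reagents that add atoms: none
Why: Cram-chelate-controlled Grignard addition, in which magnesium ties the aldehyde oxygen to the acetal oxygen in a six-membered chelate and the aryl group enters anti to the CH2C(O)Ar branch on C4, should set Cb as R (3,4-anti) while the electron-rich aryl ketone is left untouched at −78 °C.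

Step 5
Reactants: 9 (3R,4R)-1,4-bis[4-(benzyloxy)-3-methoxyphenyl]-4-hydroxy-3-[(methoxymethoxy)methyl]butan-1-one
Product: 10 (3R,4R)-1,4-bis[4-(benzyloxy)-3-methoxyphenyl]-4-[(tert-butyldimethylsilyl)oxy]-3-[(methoxymethoxy)methyl]butan-1-one
Conditions: TBSOTf, 2,6-lutidine, CH2Cl2, −78 °C (crude 9 used without delay)
Reagents that add atoms: tert-butyldimethylsilyl triflate, CC(C)(C)[Si](C)(C)OS(=O)(=O)C(F)(F)F
Why: Silylation of the secondary alcohol under buffered conditions removes the γ-hydroxy ketone (hemiketal) equilibrium and puts a bulky, poorly ionisable group on the electron-rich benzylic oxygen before the Lewis-acid step.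

Step 6
Reactants: 10 (3R,4R)-1,4-bis[4-(benzyloxy)-3-methoxyphenyl]-4-[(tert-butyldimethylsilyl)oxy]-3-[(methoxymethoxy)methyl]butan-1-one
Product: 13 [4-(benzyloxy)-3-methoxyphenyl][(3R,4R)-4-{(R)-[4-(benzyloxy)-3-methoxyphenyl][(tert-butyldimethylsilyl)oxy]methyl}oxolan-3-yl]methanone, via TMS enol ether 11 (not isolated), via oxocarbenium triflate 12 (not isolated)
Conditions: TMSOTf (1.2 equiv), iPr2NEt (1.4 equiv), CH2Cl2, 0 °C; then TMSOTf (1.0 equiv), −78 → −20 °C; aq NaHCO3
Reagents that add atoms: none
Why: TMSOTf/iPr2NEt first converts the aryl ketone, which can enolise only towards the CH2 that becomes C3, into the Z-TMS enol ether 11; the second charge of TMSOTf then silylates the unhindered terminal methoxy oxygen of the acetal, MeOSiMe3 leaves, and the formaldehyde-derived oxocarbenium ion 12 (the former protecting-group CH2, now C2) is attacked by the enol carbon, the resulting silyloxocarbenium ion losing Me3Si+ to give ketone 13. The closest known reaction type is the intramolecular Mukaiyama-type addition of an enol silane to an acetal-derived oxocarbenium ion in the one-pot TMSOTf/amine mode, the same oxocarbenium–enol recombination that gives 3-acyloxolanes in Petasis–Ferrier-type rearrangements of cyclic enol acetals. The oxolane closes in a 5-(enolexo) mode in which the O=C+ bond is endocyclic (5-endo-trig at the oxocarbenium carbon), a closure that is routine for oxocarbenium ions. The new stereocentre C3 is controlled by C4: allylic 1,3-strain in the Z-enol silane holds the C4–H bond in the enol plane, so C2 is delivered to the face anti to the silyloxybenzyl arm and the aroyl group ends trans to it, which is also the thermodynamic outcome because C3 stays epimerisable. The step needs chemoselective ionisation of the acetal in the presence of the electron-rich benzylic silyl ether, secured by the bulk of the tert-butyldimethylsilyl group, the staged amine buffer and the low temperature, and C- rather than O-alkylation of the enol silane, secured by five- over seven-membered ring formation.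

Step 7
Reactants: 13 [4-(benzyloxy)-3-methoxyphenyl][(3R,4R)-4-{(R)-[4-(benzyloxy)-3-methoxyphenyl][(tert-butyldimethylsilyl)oxy]methyl}oxolan-3-yl]methanone
Product: 14 (S)-[4-(benzyloxy)-3-methoxyphenyl][(3R,4R)-4-{(R)-[4-(benzyloxy)-3-methoxyphenyl][(tert-butyldimethylsilyl)oxy]methyl}oxolan-3-yl]methanol
Conditions: LiBH(s-Bu)3, THF, −78 °C; then H2O
Reagents that add atoms: none
Why: Felkin–Anh addition of the bulky hydride to the aryl ketone, with the C3–C4 ring bond (carrying the large silyloxybenzyl branch) anti to the incoming hydride and the ring CH2 (C2) in the inside position, should form Ca as S.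

Step 8
Reactants: 14 (S)-[4-(benzyloxy)-3-methoxyphenyl][(3R,4R)-4-{(R)-[4-(benzyloxy)-3-methoxyphenyl][(tert-butyldimethylsilyl)oxy]methyl}oxolan-3-yl]methanol
Product: 15 (S)-[4-(benzyloxy)-3-methoxyphenyl][(3R,4R)-4-{(R)-[4-(benzyloxy)-3-methoxyphenyl](hydroxy)methyl}oxolan-3-yl]methanol
Conditions: Bu4NF, THF, 0 °C → rt
Reagents that add atoms: none
Why: Fluoride-mediated desilylation should cleave the secondary silyl ether under conditions that leave the benzyl ethers and both carbinol stereocentres untouched.

Step 9
Reactants: 15 (S)-[4-(benzyloxy)-3-methoxyphenyl][(3R,4R)-4-{(R)-[4-(benzyloxy)-3-methoxyphenyl](hydroxy)methyl}oxolan-3-yl]methanol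
Product: 16 4-[(S)-hydroxy{(3R,4R)-4-[(R)-hydroxy(4-hydroxy-3-methoxyphenyl)methyl]oxolan-3-yl}methyl]-2-methoxyphenol (target)
Conditions: H2 (1 atm), Pd/C, EtOAc, rt
Reagents that add atoms: none
Why: Hydrogenolysis of the two aryl benzyl ethers over Pd/C in a neutral aprotic solvent should release both phenols while the secondary benzylic alcohols, which are not acid-activated under these conditions, are retained.

**Compound list**

1 | but-3-en-1-ol | C=CCCO | starting material
2 | 4-(methoxymethoxy)but-1-ene | C=CCCOCOC | intermediate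
3 | 3-[2-(methoxymethoxy)ethyl]-1,2,4-trioxolane (secondary ozonide, not isolated) | COCOCCC1OCOO1 | intermediate
4 | 3-(methoxymethoxy)propanal | O=CCCOCOC | intermediate
5 | 2-bromo-1-[4-(benzyloxy)-3-methoxyphenyl]ethan-1-one | COc1cc(C(=O)CBr)ccc1OCc1ccccc1 | starting material
6 | (2R)-4-[4-(benzyloxy)-3-methoxyphenyl]-2-[(methoxymethoxy)methyl]-4-oxobutanal | O=C[C@@H](COCOC)CC(=O)c1ccc(OCc2ccccc2)c(OC)c1 | intermediate
7 | 1-(benzyloxy)-4-bromo-2-methoxybenzene | COc1cc(Br)ccc1OCc1ccccc1 | starting material
8 | [4-(benzyloxy)-3-methoxyphenyl]magnesium bromide (not isolated) | COc1cc([Mg]Br)ccc1OCc1ccccc1 | intermediate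
9 | (3R,4R)-1,4-bis[4-(benzyloxy)-3-methoxyphenyl]-4-hydroxy-3-[(methoxymethoxy)methyl]butan-1-one | COc1cc(C(=O)C[C@H](COCOC)[C@@H](O)c2ccc(OCc3ccccc3)c(OC)c2)ccc1OCc1ccccc1 | intermediate
10 | (3R,4R)-1,4-bis[4-(benzyloxy)-3-methoxyphenyl]-4-[(tert-butyldimethylsilyl)oxy]-3-[(methoxymethoxy)methyl]butan-1-one | COc1cc(C(=O)C[C@H](COCOC)[C@@H](O[Si](C)(C)C(C)(C)C)c2ccc(OCc3ccccc3)c(OC)c2)ccc1OCc1ccccc1 | intermediate
11 | trimethyl{[(1Z,3R,4R)-1,4-bis[4-(benzyloxy)-3-methoxyphenyl]-4-[(tert-butyldimethylsilyl)oxy]-3-[(methoxymethoxy)methyl]but-1-en-1-yl]oxy}silane (Z-TMS enol ether of 10, not isolated) | COc1cc(/C(O[Si](C)(C)C)=C/[C@H](COCOC)[C@@H](O[Si](C)(C)C(C)(C)C)c2ccc(OCc3ccccc3)c(OC)c2)ccc1OCc1ccccc1 | intermediate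
12 | oxocarbenium triflate from 11 (O=CH2+ on the primary oxygen in place of the methoxymethyl group, not isolated) | COc1cc(/C(O[Si](C)(C)C)=C/[C@H](C[O+]=C)[C@@H](O[Si](C)(C)C(C)(C)C)c2ccc(OCc3ccccc3)c(OC)c2)ccc1OCc1ccccc1.[O-]S(=O)(=O)C(F)(F)F | intermediate
13 | [4-(benzyloxy)-3-methoxyphenyl][(3R,4R)-4-{(R)-[4-(benzyloxy)-3-methoxyphenyl][(tert-butyldimethylsilyl)oxy]methyl}oxolan-3-yl]methanone | COc1cc(C(=O)[C@H]2COC[C@@H]2[C@@H](O[Si](C)(C)C(C)(C)C)c2ccc(OCc3ccccc3)c(OC)c2)ccc1OCc1ccccc1 | intermediate
14 | (S)-[4-(benzyloxy)-3-methoxyphenyl][(3R,4R)-4-{(R)-[4-(benzyloxy)-3-methoxyphenyl][(tert-butyldimethylsilyl)oxy]methyl}oxolan-3-yl]methanol | COc1cc([C@@H](O)[C@H]2COC[C@@H]2[C@@H](O[Si](C)(C)C(C)(C)C)c2ccc(OCc3ccccc3)c(OC)c2)ccc1OCc1ccccc1 | intermediate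
15 | (S)-[4-(benzyloxy)-3-methoxyphenyl][(3R,4R)-4-{(R)-[4-(benzyloxy)-3-methoxyphenyl](hydroxy)methyl}oxolan-3-yl]methanol | COc1cc([C@@H](O)[C@H]2COC[C@@H]2[C@@H](O)c2ccc(OCc3ccccc3)c(OC)c2)ccc1OCc1ccccc1 | intermediate
16 | 4-[(S)-hydroxy{(3R,4R)-4-[(R)-hydroxy(4-hydroxy-3-methoxyphenyl)methyl]oxolan-3-yl}methyl]-2-methoxyphenol | COc1cc([C@@H](O)[C@H]2COC[C@@H]2[C@@H](O)c2ccc(O)c(OC)c2)ccc1O | target

**Summary**

Total step count: 9. Longest linear sequence: 9 steps (1 → 16); 5 and 7 enter as purchased partners.

Steps most likely to fail: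

- **Step 6.** The Lewis acid may ionise the electron-rich benzylic silyl ether (loss of the protecting group and cation chemistry at Cb), or the acetal may cleave at its inner oxygen so that the one-carbon unit is transferred away instead of closing the ring. The fallback sets out from 10 and moves the ring closure into a basic regime. Me2BBr in CH2Cl2 at −78 °C should convert the methoxymethyl ether into (3R,4R)-1,4-bis[4-(benzyloxy)-3-methoxyphenyl]-3-[(bromomethoxy)methyl]-4-[(tert-butyldimethylsilyl)oxy]butan-1-one F1. After removal of the volatiles, LiN(SiMe3)2 in THF at −78 °C should form the ketone enolate, which closes the same C2–C3 bond by intramolecular C-alkylation (5-exo-tet). The route is rejoined at 13.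

- **Step 4.** Incomplete chelation would let the open Felkin–Anh pathway compete and erode facial selectivity at Cb, and the α-stereocentre of the aldehyde may epimerise on prolonged contact with the magnesium salts. The fallback sets out from 6 and the Grignard reagent 8 and replaces substrate control by catalyst control. Reagent 8 is transmetallated with ClTi(OiPr)3 to [4-(benzyloxy)-3-methoxyphenyl]tri(propan-2-yloxy)titanium F2. F2 is added to 6 in toluene at −20 °C in the presence of Ti(OiPr)4 and (R,R)-TADDOL, the ligand enantiomer expected to deliver the aryl group to the Si face of the aldehyde and hence the R carbinol. Aqueous work-up rejoins the route at 9.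

- **Step 7.** Facial selectivity of hydride delivery may be poor if the two ring branches on C3 are not differentiated enough. The fallback sets out from 13 and uses reagent control instead of substrate control: Corey–Bakshi–Shibata reduction with (R)-2-methyl-CBS-oxazaborolidine and BH3·SMe2 in THF at −20 °C, with the aryl group as the large substituent, should give the S carbinol. It rejoins the route at 14 and makes no new compound (F0).

Further compounds
F1 | step 6 | (3R,4R)-1,4-bis[4-(benzyloxy)-3-methoxyphenyl]-3-[(bromomethoxy)methyl]-4-[(tert-butyldimethylsilyl)oxy]butan-1-one | COc1cc(C(=O)C[C@H](COCBr)[C@@H](O[Si](C)(C)C(C)(C)C)c2ccc(OCc3ccccc3)c(OC)c2)ccc1OCc1ccccc1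
F2 | step 4 | [4-(benzyloxy)-3-methoxyphenyl]tri(propan-2-yloxy)titanium | CC(C)O[Ti](OC(C)C)(OC(C)C)c1ccc(OCc2ccccc2)c(OC)c1
F0 | step 7 | none | none
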